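Remark on the chemistry: the target is taken as the 2-hydroxy-1,4-naphthoquinone tautomer that is drawn, and it has no stereocentre. Numbering used below: quinone ring C1–C4 (OH at C2), ring A C4a–C8a (methyl at C5, ketone at C6, OH at C7), ring B C1'–C6' (C1' on the ketone carbon, OH at C2' and C4', CH2 at C6'), pyranone O1''–C6''.

## The problem

Target 29 is a 2,7-dihydroxy-5-methyl-1,4-naphthoquinone whose C6 is joined through a ketone to C1' of a resorcinol ring B. C6' of ring B carries a methylene that ends in C6'' of a 4-hydroxy-2-pyranone. There is no stereocentre, so the whole difficulty is constitutional: five oxygen functions and one ketone must be placed correctly around three rings. The ketone carbon sits between the C5 methyl and C7 oxygen on one side and the C2' oxygen and C6' methylene on the other. It is therefore a tetra-ortho-substituted benzophenone, and joining two finished arenes at that carbon is the least promising bond formation available. The hydroxyquinone (Michael acceptor, reducible, base-labile), the hydroxypyranone (acidic, oxidisable enol lactone), the doubly activated CH2 and the free phenols will not survive enolate or hydride chemistry. They have to be unveiled late, and the quinone is best stored as a 1,2,4-trimethoxy ring. What makes the key step possible is the pattern of ring B: the oxygens at C2' and C4' are 1,3-related, C1' lies between the ketone carbon and C2', and C6' is β to C4'. Ring B therefore maps onto a cyclohexane-1,3-dione in which C1' is the α-carbon of an aroylacetate and C6' the β-carbon of a methyl enone, so the ring can be grown on the ketone instead of being attached to it. The only stereocentre met on the way (C6' of the dione) is racemic and disappears on aromatisation.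

## Retrosynthesis

**29 back to 26 (protecting groups).** No skeletal bond is cut. The two benzyl–oxygen bonds on ring B and the methyl–oxygen bond at C7 are cleaved by a boron halide, giving 28. The C2 methyl ether of the quinone is exchanged by hydroxide, giving 27. The C1 and C4 methyl ethers are removed oxidatively by tetravalent cerium, giving 26. Benzyl is preferred to methyl on ring B because a methoxy group para to the ketone is the one ether that would need forcing conditions on a fully unveiled polyphenol. The C7 methyl ether is ortho to the ketone and cleaves under the same mild Lewis acid. The forward oxidation must select the trimethoxy ring over the pyranone enol.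

**26 back to 21 and 22 (pyranone).** The O1''–C2'' bond is cut (lactonisation of acylketene 25, generated by heating 24) and the C5''–C6'' bond is cut (vinylogous Claisen acylation of dioxinone 22 by acyl imidazolide 23 from acid 21). The neighbouring option, alkylating a preformed pyranone anion with a benzylic electrophile ortho to the hindered ketone, needs a dianion and a crowded SN2 reaction. The dioxinone brings four carbons in masked form and closes the ring without base. The forward acylation must outrun proton transfer from the arylacetyl CH2.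

**21 back to 16 (oxidation level of ring B and its side chain).** Acid 21 comes from alcohol 19 via aldehyde 20, 19 from silyl ether 18, 18 from resorcinol 17, and 17 from dione 16 by removing two hydrogens across C5'–C6'. The two-carbon arm is carried as a silyl ether and not as an ester. An ester would offer the annulation a second six-membered Claisen closure and would make the enone γ-acidic. The dehydrogenation must leave the electron-rich naphthalene alone.

**16 back to 11 and 14 (key disconnection).** The C1'–C6' and C2'–C3' bonds are cut. This removes ring B entirely and leaves an aroylacetate 11 and an acyclic enone 14, with 15 as the open-chain adduct. Its advantage over any arene–acyl union is that the crowded ketone is already present in 11 and is never attacked. The forward reaction must close on the ester and not on the aroyl carbonyl.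

**14 back to 12.** The C5'=C6' double bond is cut by Wittig olefination of aldehyde 13, which comes from commercial mono-silylated diol 12.

**11 back to 8.** The bond between the ketone carbon and C1' is cut by homologation of aldehyde 10 with a diazoacetic ester. Claisen condensation of ester 8 with an acetate enolate is the obvious neighbour, but the di-ortho-substituted ester would resist it. The aldehyde, reached through alcohol 9, is small enough to react.

**8 back to 1 and 3 (naphthalene).** Reductive methylation relates 8 to quinone 6 through hydroquinone 7. Ring A of 6 is cut at C4a–C5 and C8–C8a (Diels–Alder, adduct 5) into bromoquinone 2 and bis(silyloxy)diene 4. Diene 4 carries the methyl, the carboxyl carbon and the oxygen in the right order and at the right oxidation level. It comes in one step from commercial tricarbonyl compound 3, and 2 comes in one step from commercial arene 1. The cycloaddition must place the diene CH2 terminus on the unsubstituted carbon next to C–Br.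

## Roads not taken

**Alternative 1:** The cut is the O1''–C2'' lactone bond only. Heating the β-keto dioxinone A1 in toluene would generate an acylketene that is captured by the enol oxygen of the C6'' ketone, giving pyranone A2. The step is neutral, needs no reagent and forms the most fragile ring last. Taken by itself it is more dependable than the Michael–Claisen annulation, and that is conceded. As a strategy, however, it dismantles only the simplest ring. A1 still contains the tetra-ortho-substituted benzophenone, which would have to be made by joining two finished arenes at the hindered carbon. The all-methyl protection of A2 also leaves a methoxy group para to the ketone to be cleaved at the very end. The chosen plan loses nothing here, because it uses the same ring closure as step 16 (24 to 26). What it sets against the greater reliability of this key step is that its own key step solves the benzophenone problem, which Alternative 1 leaves open.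

**Alternative 2:** The cut is C1–C2, C3–C4 and C1–C8a of the quinone ring. The aryl(methoxy)carbene complex of zerovalent chromium A3 would combine with a terminal alkoxyalkyne and one carbonyl ligand to give naphthol A4 (Dötz benzannulation). Three bonds form in one operation, and the four oxygens of that ring emerge fully differentiated. The orientation is fixed by the alkyne, which is better founded than the halogen-directed orientation the chosen plan relies on in step 3. The weak points are these:
- Cr(CO)6 is used stoichiometrically.
- The ortho methyl group next to the carbene carbon slows CO insertion and favours indene and cyclobutenone by-products.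
- The tetrasubstituted aryl precursor of A3 needs several steps.
- A4 contributes nothing to ring B or the hindered ketone.

It is really an alternative to steps 1–4 and could feed the same key step through aldehyde 10. The chosen plan sets against its regiochemical certainty a shorter naphthalene synthesis from two commercial partners, no stoichiometric heavy metal, and a dibromoquinone fallback that removes the regiochemical doubt.

**Alternative 3:** The cut is C4a–C5 and C8–C8a, made late. The acyl silyloxy diene A5, which already carries ring B and the pyranone, would add to bromoquinone 2. Loss of HBr, enolisation and air oxidation would give naphthoquinone A6. This is the most convergent plan. The quinone also arrives at its final oxidation state, so no tetravalent cerium ever meets the pyranone; in that respect it is better than the chosen route. Its weak points are these: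
- The aroyl group of A5 is the same hindered ketone, so the difficult carbonyl must still be made, by acylating a di-ortho-substituted benzoyl unit.
- The dicarbonyl precursor of A5 must enolise at the acetyl methyl and not at the γ-methyl of the ethylidene group, and the ethylidene geometry must place the methyl outside the diene.
- The acyl group lowers the diene's reactivity.
- The 4-methoxypyranone of A6 needs a final O-demethylation that competes with lactone opening.

The chosen plan uses the same cycloaddition early (step 3) with the simple symmetric diene 4, for which none of these questions arise. It then forms the ketone's second aryl ring by annulation.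

Key step: step 10

## Route

Step 1
Reactants: 1 1-bromo-2,4,5-trimethoxybenzene
Product: 2 2-bromo-5-methoxy-1,4-benzoquinone
Conditions: (NH4)2Ce(NO3)6 (2.5 equiv), MeCN/H2O, 0 °C
Reagents that add atoms: water, O
Why: Oxidative demethylation of a para-dimethoxyarene by tetravalent cerium; the mutually para methoxy groups at C2 and C5 leave as methanol and water supplies the carbonyl oxygens, while the C4 methoxy group survives as the vinylogous ester and the bromine is untouched.

Step 2
Reactants: 3 ethyl 2-acetyl-3-oxobutanoate
Product: 4 ethyl 3-(trimethylsilyloxy)-2-[1-(trimethylsilyloxy)ethenyl]but-2-enoate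
Conditions: Me3SiOTf (2.2 equiv), Et3N, Et2O, 0 °C to rt; used crude
Reagents that add atoms: trimethylsilyl trifluoromethanesulfonate, C[Si](C)(C)OS(=O)(=O)C(F)(F)F
Why: Silyl enol ether formation by soft enolisation; the enolised tricarbonyl is silylated once and then deprotonated at an acetyl methyl, and since the two acetyl groups are equivalent only one diene constitution can form, the alkene geometry being irrelevant because that carbon becomes aromatic.

Step 3
Reactants: 2 2-bromo-5-methoxy-1,4-benzoquinone; 4 ethyl 3-(trimethylsilyloxy)-2-[1-(trimethylsilyloxy)ethenyl]but-2-enoate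
Product: 6 ethyl 3-hydroxy-6-methoxy-1-methyl-5,8-dioxo-5,8-dihydronaphthalene-2-carboxylate, via bromo cycloadduct 5 (not isolated)
Conditions: toluene, −20 °C to rt; then SiO2, CH2Cl2; then 1 M HCl, THF
Reagents that add atoms: none
Why: Diels–Alder reaction of a bromoquinone with a 2,4-bis(silyloxy)-1,3-diene, the established way to 3-hydroxy-1-methyl-2-carboxylate arenes; the nucleophilic CH2 terminus of 4 should bond to the unsubstituted carbon next to C–Br (halogen-directed orientation) on the more electron-poor double bond, and loss of HBr and Me3SiOH from 5 with hydrolysis of the aryl silyl ether gives the quinone directly at the right oxidation level.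

Step 4
Reactants: 6 ethyl 3-hydroxy-6-methoxy-1-methyl-5,8-dioxo-5,8-dihydronaphthalene-2-carboxylate
Product: 8 ethyl 3,5,6,8-tetramethoxy-1-methylnaphthalene-2-carboxylate, via hydroquinone 7 (not isolated)
Conditions: Na2S2O4, EtOAc/H2O, rt; then Me2SO4, K2CO3, acetone, reflux, N2
Reagents that add atoms: dimethyl sulfate, COS(=O)(=O)OC
Why: Reductive methylation; dithionite reduces the quinone to 7 and Williamson etherification caps both hydroquinone hydroxyls and the C3 phenol, so the quinone is stored as a trimethoxy ring that tolerates hydride, enolate and fluoride chemistry.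

Step 5
Reactants: 8 ethyl 3,5,6,8-tetramethoxy-1-methylnaphthalene-2-carboxylate
Product: 9 (3,5,6,8-tetramethoxy-1-methylnaphthalen-2-yl)methanol
Conditions: LiAlH4, THF, 0 °C to reflux
Reagents that add atoms: none
Why: Hydride reduction of an ester; the small hydride reduces the di-ortho-substituted ester that would resist attack by carbon nucleophiles.

Step 6
Reactants: 9 (3,5,6,8-tetramethoxy-1-methylnaphthalen-2-yl)methanol
Product: 10 3,5,6,8-tetramethoxy-1-methylnaphthalene-2-carbaldehyde
Conditions: activated MnO2, CH2Cl2, rt
Reagents that add atoms: none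
Why: MnO2 oxidation of an electron-rich benzylic alcohol, which stops at the aldehyde and leaves the methoxynaphthalene untouched.

Step 7
Reactants: 10 3,5,6,8-tetramethoxy-1-methylnaphthalene-2-carbaldehyde
Product: 11 ethyl 3-oxo-3-(3,5,6,8-tetramethoxy-1-methylnaphthalen-2-yl)propanoate
Conditions: N2CHCO2Et, SnCl2 (10 mol%), CH2Cl2, rt
Reagents that add atoms: ethyl diazoacetate, CCOC(=O)C=[N+]=[N-]
Why: Roskamp homologation; the tin-activated aldehyde is attacked by the diazo carbon and a 1,2-hydride shift with loss of N2 gives the β-keto ester, so the bond from the ketone carbon to C1' forms without any attack on a hindered ester.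

Step 8
Reactants: 12 3-(tert-butyldimethylsilyloxy)propan-1-ol
Product: 13 3-(tert-butyldimethylsilyloxy)propanal
Conditions: TEMPO (10 mol%), PhI(OAc)2, CH2Cl2, rt
Reagents that add atoms: none
Why: Oxoammonium (TEMPO) oxidation of a primary alcohol to the aldehyde under non-acidic conditions that spare the silyl ether.

Step 9
Reactants: 13 3-(tert-butyldimethylsilyloxy)propanal
Product: 14 (E)-6-(tert-butyldimethylsilyloxy)hex-3-en-2-one
Conditions: Ph3P=CHC(O)CH3, CH2Cl2, rt
Reagents that add atoms: 1-(triphenylphosphoranylidene)propan-2-one, CC(=O)C=P(c1ccccc1)(c1ccccc1)c1ccccc1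
Why: Wittig olefination with a stabilised acyl ylide, which gives the (E)-enone.

Step 10
Reactants: 11 ethyl 3-oxo-3-(3,5,6,8-tetramethoxy-1-methylnaphthalen-2-yl)propanoate; 14 (E)-6-(tert-butyldimethylsilyloxy)hex-3-en-2-one
Product: 16 5-[2-(tert-butyldimethylsilyloxy)ethyl]-3-hydroxy-4-(3,5,6,8-tetramethoxy-1-methyl-2-naphthoyl)cyclohex-3-en-1-one (racemic), via Michael adduct 15 (not isolated)
Conditions: NaOEt (2.2 equiv), EtOH, 0 °C to reflux; then 1 M HCl
Reagents that add atoms: none
Why: Ethoxide converts 11 into the stabilised aroylacetate enolate, which adds through C1' to the β-carbon C6' of enone 14 to give adduct 15 (Michael addition). Proton exchange in ethanol then makes the methyl ketone enolate of 15 available, and its methyl carbon C3' attacks the ester carbonyl C2' with loss of ethoxide (Claisen condensation). The closest known reaction type is the Michael–Claisen annulation of malonates or acetoacetates with methyl enones that gives dimedone, dihydroorsellinates and 5-alkylcyclohexane-1,3-diones. The six-membered carbocycle closes by a 6-exo-trig attack of the enolate carbon on the ester carbonyl. The product is a tricarbonyl compound far more acidic than ethanol, so it is removed as its sodium enolate and the sequence is pulled to completion; acid then releases 16 as the hydrogen-bonded enol. The one stereocentre that persists (C6', ring position 5 of 16) is formed without control and is racemic, C1' is enolised, and the stereocentre is erased in step 11. The selectivity needed is Claisen closure on the ester in preference to aldol closure of the same enolate on the aroyl carbonyl. That carbonyl is flanked by the C1 methyl and C3 methoxy groups of the naphthalene and is shielded, any aldol adduct forms reversibly, and only the Claisen product is trapped as an enolate.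

Step 11
Reactants: 16 5-[2-(tert-butyldimethylsilyloxy)ethyl]-3-hydroxy-4-(3,5,6,8-tetramethoxy-1-methyl-2-naphthoyl)cyclohex-3-en-1-one
Product: 17 {2-[2-(tert-butyldimethylsilyloxy)ethyl]-4,6-dihydroxyphenyl}(3,5,6,8-tetramethoxy-1-methylnaphthalen-2-yl)methanone
Conditions: DDQ (1.1 equiv), 1,4-dioxane, rt to 50 °C
Reagents that add atoms: none
Why: Quinone dehydrogenation of a cyclohexane-1,3-dione to a resorcinol, as used for dihydroorsellinates; hydride is abstracted from C6'–H, which is allylic to the electron-rich enol, and the resulting enedione tautomerises to the arene, the acylated naphthalene being a much poorer hydride donor.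

Step 12
Reactants: 17 {2-[2-(tert-butyldimethylsilyloxy)ethyl]-4,6-dihydroxyphenyl}(3,5,6,8-tetramethoxy-1-methylnaphthalen-2-yl)methanone
Product: 18 {2,4-bis(benzyloxy)-6-[2-(tert-butyldimethylsilyloxy)ethyl]phenyl}(3,5,6,8-tetramethoxy-1-methylnaphthalen-2-yl)methanone
Conditions: BnBr (2.5 equiv), K2CO3, DMF, 60 °C
Reagents that add atoms: benzyl bromide, BrCc1ccccc1
Why: Williamson etherification of both phenols before the oxidation and enolate steps; benzyl is chosen so that the ether para to the ketone can be removed at low temperature at the end.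

Step 13
Reactants: 18 {2,4-bis(benzyloxy)-6-[2-(tert-butyldimethylsilyloxy)ethyl]phenyl}(3,5,6,8-tetramethoxy-1-methylnaphthalen-2-yl)methanone
Product: 19 [2,4-bis(benzyloxy)-6-(2-hydroxyethyl)phenyl](3,5,6,8-tetramethoxy-1-methylnaphthalen-2-yl)methanone
Conditions: Bu4NF, THF, 0 °C to rt
Reagents that add atoms: none
Why: Fluoride cleavage of the primary silyl ether; benzyl and methyl ethers and the hindered ketone are inert.

Step 14
Reactants: 19 [2,4-bis(benzyloxy)-6-(2-hydroxyethyl)phenyl](3,5,6,8-tetramethoxy-1-methylnaphthalen-2-yl)methanone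
Product: 21 2-[3,5-bis(benzyloxy)-2-(3,5,6,8-tetramethoxy-1-methyl-2-naphthoyl)phenyl]acetic acid, via arylacetaldehyde 20 (not isolated)
Conditions: TEMPO (20 mol%), PhI(OAc)2 (2.5 equiv), MeCN/H2O, rt
Reagents that add atoms: water, O
Why: Oxoammonium oxidation in wet acetonitrile takes the primary alcohol through aldehyde 20 and its hydrate to the acid in one flask, avoiding chromium or chlorine oxidants that would attack the electron-rich naphthalene.

Step 15
Reactants: 21 2-[3,5-bis(benzyloxy)-2-(3,5,6,8-tetramethoxy-1-methyl-2-naphthoyl)phenyl]acetic acid; 22 2,2,6-trimethyl-4H-1,3-dioxin-4-one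
Product: 24 6-{3-[3,5-bis(benzyloxy)-2-(3,5,6,8-tetramethoxy-1-methyl-2-naphthoyl)phenyl]-2-oxopropyl}-2,2-dimethyl-4H-1,3-dioxin-4-one, via acyl imidazolide 23 (not isolated)
Conditions: 1,1'-carbonyldiimidazole, THF, rt; then added to 22 (3 equiv) and LiN(SiMe3)2 (3 equiv), THF, −78 to −40 °C; NH4Cl
Reagents that add atoms: none
Why: γ-Acylation of the lithium dienolate of a dioxinone (vinylogous Claisen condensation) by acyl imidazolide 23; excess dienolate is used because 24 is more acidic than 22, and the tetra-ortho-substituted diaryl ketone is too hindered to compete as an electrophile.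

Step 16
Reactants: 24 6-{3-[3,5-bis(benzyloxy)-2-(3,5,6,8-tetramethoxy-1-methyl-2-naphthoyl)phenyl]-2-oxopropyl}-2,2-dimethyl-4H-1,3-dioxin-4-one
Product: 26 6-{[3,5-bis(benzyloxy)-2-(3,5,6,8-tetramethoxy-1-methyl-2-naphthoyl)phenyl]methyl}-4-hydroxy-2H-pyran-2-one, via acylketene 25 (not isolated)
Conditions: toluene, 110 °C
Reagents that add atoms: none
Why: Thermal retro-[4+2] fragmentation of the dioxinone expels acetone and gives acylketene 25, whose C6'' ketone, as its enol, adds through oxygen to the ketene carbon (lactonisation) to give the 4-hydroxy-2-pyranone without base.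

Step 17
Reactants: 26 6-{[3,5-bis(benzyloxy)-2-(3,5,6,8-tetramethoxy-1-methyl-2-naphthoyl)phenyl]methyl}-4-hydroxy-2H-pyran-2-one
Product: 27 6-{[3,5-bis(benzyloxy)-2-(3,6-dimethoxy-1-methyl-5,8-dioxo-5,8-dihydronaphthalene-2-carbonyl)phenyl]methyl}-4-hydroxy-2H-pyran-2-one
Conditions: (NH4)2Ce(NO3)6 (2.5 equiv), MeCN/H2O, 0 °C, short reaction time
Reagents that add atoms: water, O
Why: Oxidative demethylation by tetravalent cerium of the mutually para 5- and 8-methoxy groups of the trimethoxy ring, the most electron-rich part of the molecule; the 6-methoxy group stays as the methoxyquinone, and the benzyl ethers, the anisole-type ring A and the acylated ring B are much harder to oxidise.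

Step 18
Reactants: 27 6-{[3,5-bis(benzyloxy)-2-(3,6-dimethoxy-1-methyl-5,8-dioxo-5,8-dihydronaphthalene-2-carbonyl)phenyl]methyl}-4-hydroxy-2H-pyran-2-one
Product: 28 6-{[3,5-bis(benzyloxy)-2-(6-hydroxy-3-methoxy-1-methyl-5,8-dioxo-5,8-dihydronaphthalene-2-carbonyl)phenyl]methyl}-4-hydroxy-2H-pyran-2-one
Conditions: LiOH, THF/H2O, 0 °C to rt; then 1 M HCl
Reagents that add atoms: lithium hydroxide, [Li+].[OH-]
Why: Addition–elimination of hydroxide at the vinylogous ester carbon of the 2-methoxy-1,4-quinone (vinylogous saponification); the pyranone is protected as its anion and the aryl ethers do not react.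

Step 19
Reactants: 28 6-{[3,5-bis(benzyloxy)-2-(6-hydroxy-3-methoxy-1-methyl-5,8-dioxo-5,8-dihydronaphthalene-2-carbonyl)phenyl]methyl}-4-hydroxy-2H-pyran-2-one
Product: 29 6-{[2-(3,6-dihydroxy-1-methyl-5,8-dioxo-5,8-dihydronaphthalene-2-carbonyl)-3,5-dihydroxyphenyl]methyl}-4-hydroxy-2H-pyran-2-one
Conditions: BBr3 (8 equiv), CH2Cl2, −78 to 0 °C; then H2O
Reagents that add atoms: none
Why: Lewis acid ether cleavage; the two benzyl ethers cleave at low temperature and the methyl ether ortho to the ketone on ring A is activated by boron coordination to the carbonyl oxygen, and hydrolysis of the borates should give 29, which has no stereocentre.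

## Compound list

1 | 1-bromo-2,4,5-trimethoxybenzene | COc1cc(OC)c(Br)cc1OC | starting material
2 | 2-bromo-5-methoxy-1,4-benzoquinone | COC1=CC(=O)C(Br)=CC1=O | intermediate
3 | ethyl 2-acetyl-3-oxobutanoate | CCOC(=O)C(C(C)=O)C(C)=O | starting material
4 | ethyl 3-(trimethylsilyloxy)-2-[1-(trimethylsilyloxy)ethenyl]but-2-enoate (mixture of alkene isomers) | CCOC(=O)C(C(=C)O[Si](C)(C)C)=C(C)O[Si](C)(C)C | intermediate
5 | ethyl 8a-bromo-6-methoxy-1-methyl-5,8-dioxo-1,3-bis(trimethylsilyloxy)-1,4,4a,5,8,8a-hexahydronaphthalene-2-carboxylate (mixture of diastereomers) | CCOC(=O)C1=C(O[Si](C)(C)C)CC2C(=O)C(OC)=CC(=O)C2(Br)C1(C)O[Si](C)(C)C | intermediate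
6 | ethyl 3-hydroxy-6-methoxy-1-methyl-5,8-dioxo-5,8-dihydronaphthalene-2-carboxylate | CCOC(=O)c1c(C)c2C(=O)C=C(OC)C(=O)c2cc1O | intermediate
7 | ethyl 3,5,8-trihydroxy-6-methoxy-1-methylnaphthalene-2-carboxylate | CCOC(=O)c1c(C)c2c(O)cc(OC)c(O)c2cc1O | intermediate
8 | ethyl 3,5,6,8-tetramethoxy-1-methylnaphthalene-2-carboxylate | CCOC(=O)c1c(C)c2c(OC)cc(OC)c(OC)c2cc1OC | intermediate
9 | (3,5,6,8-tetramethoxy-1-methylnaphthalen-2-yl)methanol | Cc1c(CO)c(OC)cc2c1c(OC)cc(OC)c2OC | intermediate
10 | 3,5,6,8-tetramethoxy-1-methylnaphthalene-2-carbaldehyde | Cc1c(C=O)c(OC)cc2c1c(OC)cc(OC)c2OC | intermediate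
11 | ethyl 3-oxo-3-(3,5,6,8-tetramethoxy-1-methylnaphthalen-2-yl)propanoate | Cc1c(C(=O)CC(=O)OCC)c(OC)cc2c1c(OC)cc(OC)c2OC | intermediate
12 | 3-(tert-butyldimethylsilyloxy)propan-1-ol | CC(C)(C)[Si](C)(C)OCCCO | starting material
13 | 3-(tert-butyldimethylsilyloxy)propanal | CC(C)(C)[Si](C)(C)OCCC=O | intermediate
14 | (E)-6-(tert-butyldimethylsilyloxy)hex-3-en-2-one | CC(=O)/C=C/CCO[Si](C)(C)C(C)(C)C | intermediate
15 | ethyl 3-[2-(tert-butyldimethylsilyloxy)ethyl]-5-oxo-2-(3,5,6,8-tetramethoxy-1-methyl-2-naphthoyl)hexanoate (mixture of racemic diastereomers) | Cc1c(C(=O)C(C(=O)OCC)C(CCO[Si](C)(C)C(C)(C)C)CC(C)=O)c(OC)cc2c1c(OC)cc(OC)c2OC | intermediate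
16 | 5-[2-(tert-butyldimethylsilyloxy)ethyl]-3-hydroxy-4-(3,5,6,8-tetramethoxy-1-methyl-2-naphthoyl)cyclohex-3-en-1-one (racemic, one enantiomer drawn) | Cc1c(C(=O)C3=C(O)CC(=O)C[C@@H]3CCO[Si](C)(C)C(C)(C)C)c(OC)cc2c1c(OC)cc(OC)c2OC | intermediate
17 | {2-[2-(tert-butyldimethylsilyloxy)ethyl]-4,6-dihydroxyphenyl}(3,5,6,8-tetramethoxy-1-methylnaphthalen-2-yl)methanone | Cc1c(C(=O)c3c(O)cc(O)cc3CCO[Si](C)(C)C(C)(C)C)c(OC)cc2c1c(OC)cc(OC)c2OC | intermediate
18 | {2,4-bis(benzyloxy)-6-[2-(tert-butyldimethylsilyloxy)ethyl]phenyl}(3,5,6,8-tetramethoxy-1-methylnaphthalen-2-yl)methanone | Cc1c(C(=O)c3c(OCc4ccccc4)cc(OCc4ccccc4)cc3CCO[Si](C)(C)C(C)(C)C)c(OC)cc2c1c(OC)cc(OC)c2OC | intermediate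
19 | [2,4-bis(benzyloxy)-6-(2-hydroxyethyl)phenyl](3,5,6,8-tetramethoxy-1-methylnaphthalen-2-yl)methanone | Cc1c(C(=O)c3c(OCc4ccccc4)cc(OCc4ccccc4)cc3CCO)c(OC)cc2c1c(OC)cc(OC)c2OC | intermediate
20 | 2-[3,5-bis(benzyloxy)-2-(3,5,6,8-tetramethoxy-1-methyl-2-naphthoyl)phenyl]acetaldehyde | Cc1c(C(=O)c3c(OCc4ccccc4)cc(OCc4ccccc4)cc3CC=O)c(OC)cc2c1c(OC)cc(OC)c2OC | intermediate
21 | 2-[3,5-bis(benzyloxy)-2-(3,5,6,8-tetramethoxy-1-methyl-2-naphthoyl)phenyl]acetic acid | Cc1c(C(=O)c3c(OCc4ccccc4)cc(OCc4ccccc4)cc3CC(=O)O)c(OC)cc2c1c(OC)cc(OC)c2OC | intermediate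
22 | 2,2,6-trimethyl-4H-1,3-dioxin-4-one | CC1=CC(=O)OC(C)(C)O1 | starting material
23 | 2-[3,5-bis(benzyloxy)-2-(3,5,6,8-tetramethoxy-1-methyl-2-naphthoyl)phenyl]-1-(1H-imidazol-1-yl)ethan-1-one | Cc1c(C(=O)c3c(OCc4ccccc4)cc(OCc4ccccc4)cc3CC(=O)n4ccnc4)c(OC)cc2c1c(OC)cc(OC)c2OC | intermediate
24 | 6-{3-[3,5-bis(benzyloxy)-2-(3,5,6,8-tetramethoxy-1-methyl-2-naphthoyl)phenyl]-2-oxopropyl}-2,2-dimethyl-4H-1,3-dioxin-4-one | Cc1c(C(=O)c3c(OCc4ccccc4)cc(OCc4ccccc4)cc3CC(=O)CC3=CC(=O)OC(C)(C)O3)c(OC)cc2c1c(OC)cc(OC)c2OC | intermediate
25 | 6-[3,5-bis(benzyloxy)-2-(3,5,6,8-tetramethoxy-1-methyl-2-naphthoyl)phenyl]hex-1-ene-1,3,5-trione | Cc1c(C(=O)c3c(OCc4ccccc4)cc(OCc4ccccc4)cc3CC(=O)CC(=O)C=C=O)c(OC)cc2c1c(OC)cc(OC)c2OC | intermediate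
26 | 6-{[3,5-bis(benzyloxy)-2-(3,5,6,8-tetramethoxy-1-methyl-2-naphthoyl)phenyl]methyl}-4-hydroxy-2H-pyran-2-one | Cc1c(C(=O)c3c(OCc4ccccc4)cc(OCc4ccccc4)cc3Cc3cc(O)cc(=O)o3)c(OC)cc2c1c(OC)cc(OC)c2OC | intermediate
27 | 6-{[3,5-bis(benzyloxy)-2-(3,6-dimethoxy-1-methyl-5,8-dioxo-5,8-dihydronaphthalene-2-carbonyl)phenyl]methyl}-4-hydroxy-2H-pyran-2-one | Cc1c(C(=O)c3c(OCc4ccccc4)cc(OCc4ccccc4)cc3Cc3cc(O)cc(=O)o3)c(OC)cc2c1C(=O)C=C(OC)C2=O | intermediate
28 | 6-{[3,5-bis(benzyloxy)-2-(6-hydroxy-3-methoxy-1-methyl-5,8-dioxo-5,8-dihydronaphthalene-2-carbonyl)phenyl]methyl}-4-hydroxy-2H-pyran-2-one | Cc1c(C(=O)c3c(OCc4ccccc4)cc(OCc4ccccc4)cc3Cc3cc(O)cc(=O)o3)c(OC)cc2c1C(=O)C=C(O)C2=O | intermediate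
29 | 6-{[2-(3,6-dihydroxy-1-methyl-5,8-dioxo-5,8-dihydronaphthalene-2-carbonyl)-3,5-dihydroxyphenyl]methyl}-4-hydroxy-2H-pyran-2-one (CNP0141484.0) | Cc1c(C(=O)c2c(O)cc(O)cc2Cc2cc(O)cc(=O)o2)c(O)cc2c1C(=O)C=C(O)C2=O | target

## Step count and least certain steps

Total: 19 steps. Longest linear sequence: 16 steps (1, 2, 6, 8, 9, 10, 11, 16, 17, 18, 19, 21, 24, 26, 27, 28, 29).

**Step 10 (key step).** Three processes could divert it. The methyl enolate of 15 may close by aldol addition on the aroyl carbonyl. Ethoxide may cleave the aroylacetate by retro-Claisen attack. Enone 14 may be lost through γ-deprotonation and expulsion of silyloxide before it is captured. Fallback: the two bond formations are separated. Starting from 11 and 14, the conjugate addition is run alone with a catalytic amine base (DBU, MeCN, rt), where no alkoxide is present and the enone is not exposed to strong base, and adduct 15 is isolated. Ring closure is then carried out on pure 15 with KOtBu in tBuOH/THF, where the bulky alkoxide does not attack the ketone. The sequence returns to the route at 16.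

**Step 3.** The methoxy group of 2 polarises the quinone in the opposite sense to the bromine, so orientation could erode. The hindered terminus of 4 could also stop at a Michael adduct instead of closing the ring. Fallback: starting from diene 4, the cycloaddition is run with commercial 2,5-dibromo-1,4-benzoquinone, in which only halogen governs orientation. This should give ethyl 6-bromo-3-hydroxy-1-methyl-5,8-dioxo-5,8-dihydronaphthalene-2-carboxylate F1. Methoxide (NaOMe, MeOH, 0 °C) then replaces the bromine by ipso addition–elimination, and the sequence returns at 6. The hindered ester should resist exchange, and a methyl ester would in any case be reduced to the same alcohol 9.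

**Step 7.** With an electron-rich aryl group, aryl migration can compete with the hydride shift in the tin-bound diazonium intermediate, and addition to the di-ortho-substituted aldehyde may be slow. Fallback: starting from 10, aldol addition of the lithium enolate of ethyl acetate (LiN(iPr)2, THF, −78 °C) gives ethyl 3-hydroxy-3-(3,5,6,8-tetramethoxy-1-methylnaphthalen-2-yl)propanoate F2. Dess–Martin oxidation of F2 returns to the route at 11.

**Step 11.** The high-potential quinone may engage the tetramethoxynaphthalene (charge transfer, oxidation at the C1 methyl) or couple with the enol instead of abstracting hydride. Fallback: a Saegusa–Ito dehydrogenation. Starting from 16, Me3SiOTf and Et3N give the bis(silyl) dienol ether [6-[2-(tert-butyldimethylsilyloxy)ethyl]-2,4-bis(trimethylsilyloxy)cyclohexa-1,3-dien-1-yl](3,5,6,8-tetramethoxy-1-methylnaphthalen-2-yl)methanone F3. Pd(OAc)2 in MeCN then forms a palladium enolate that undergoes β-hydride elimination across C5'–C6'. Mild K2CO3/MeOH work-up removes the aryl trimethylsilyl groups, and the sequence returns at 17.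

**Step 15.** Proton transfer from the acidic arylacetyl CH2 of 23 to the dienolate would quench both partners, and O-acylation is possible. Fallback: the electrophile is changed from acyl to aldehyde. Starting from 19, Dess–Martin oxidation gives aldehyde 20, isolated this time. A Mukaiyama vinylogous aldol reaction (BF3·OEt2, CH2Cl2, −78 °C) is run with [(2,2-dimethyl-6-methylidene-6H-1,3-dioxin-4-yl)oxy]trimethylsilane F4, made from 22 with LiN(SiMe3)2 and Me3SiCl. It gives 6-{3-[3,5-bis(benzyloxy)-2-(3,5,6,8-tetramethoxy-1-methyl-2-naphthoyl)phenyl]-2-hydroxypropyl}-2,2-dimethyl-4H-1,3-dioxin-4-one F5. Dess–Martin oxidation of F5 returns to the route at 24.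

**Step 17.** One-electron oxidation of the acidic pyranone enol by tetravalent cerium may compete with oxidation of the trimethoxy ring, and some ortho-quinone may form. Fallback: the order is changed so that the oxidant never meets the hydroxypyranone. Starting from 24, which has no acidic enol, (NH4)2Ce(NO3)6 in MeCN/H2O gives 6-{3-[3,5-bis(benzyloxy)-2-(3,6-dimethoxy-1-methyl-5,8-dioxo-5,8-dihydronaphthalene-2-carbonyl)phenyl]-2-oxopropyl}-2,2-dimethyl-4H-1,3-dioxin-4-one F6. Heating F6 in toluene closes the pyranone under neutral conditions that the quinone tolerates, and the sequence returns at 27.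

## Further compounds

F0 | step 10 | none | none
F1 | step 3 | ethyl 6-bromo-3-hydroxy-1-methyl-5,8-dioxo-5,8-dihydronaphthalene-2-carboxylate | CCOC(=O)c1c(C)c2C(=O)C=C(Br)C(=O)c2cc1O
F2 | step 7 | ethyl 3-hydroxy-3-(3,5,6,8-tetramethoxy-1-methylnaphthalen-2-yl)propanoate (racemic) | CCOC(=O)CC(O)c1c(C)c2c(OC)cc(OC)c(OC)c2cc1OC
F3 | step 11 | [6-[2-(tert-butyldimethylsilyloxy)ethyl]-2,4-bis(trimethylsilyloxy)cyclohexa-1,3-dien-1-yl](3,5,6,8-tetramethoxy-1-methylnaphthalen-2-yl)methanone (racemic) | Cc1c(C(=O)C3=C(O[Si](C)(C)C)C=C(O[Si](C)(C)C)CC3CCO[Si](C)(C)C(C)(C)C)c(OC)cc2c1c(OC)cc(OC)c2OC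
F4 | step 15 | [(2,2-dimethyl-6-methylidene-6H-1,3-dioxin-4-yl)oxy]trimethylsilane | C=C1C=C(O[Si](C)(C)C)OC(C)(C)O1
F5 | step 15 | 6-{3-[3,5-bis(benzyloxy)-2-(3,5,6,8-tetramethoxy-1-methyl-2-naphthoyl)phenyl]-2-hydroxypropyl}-2,2-dimethyl-4H-1,3-dioxin-4-one (racemic) | Cc1c(C(=O)c3c(OCc4ccccc4)cc(OCc4ccccc4)cc3CC(O)CC3=CC(=O)OC(C)(C)O3)c(OC)cc2c1c(OC)cc(OC)c2OC
F6 | step 17 | 6-{3-[3,5-bis(benzyloxy)-2-(3,6-dimethoxy-1-methyl-5,8-dioxo-5,8-dihydronaphthalene-2-carbonyl)phenyl]-2-oxopropyl}-2,2-dimethyl-4H-1,3-dioxin-4-one | Cc1c(C(=O)c3c(OCc4ccccc4)cc(OCc4ccccc4)cc3CC(=O)CC3=CC(=O)OC(C)(C)O3)c(OC)cc2c1C(=O)C=C(OC)C2=O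
A1 | alternative 1 | 6-{3-[3,5-dimethoxy-2-(3,5,6,8-tetramethoxy-1-methyl-2-naphthoyl)phenyl]-2-oxopropyl}-2,2-dimethyl-4H-1,3-dioxin-4-one | Cc1c(C(=O)c3c(OC)cc(OC)cc3CC(=O)CC3=CC(=O)OC(C)(C)O3)c(OC)cc2c1c(OC)cc(OC)c2OC
A2 | alternative 1 | 6-[3,5-dimethoxy-2-(3,5,6,8-tetramethoxy-1-methyl-2-naphthoyl)benzyl]-4-hydroxy-2H-pyran-2-one | Cc1c(C(=O)c3c(OC)cc(OC)cc3Cc3cc(O)cc(=O)o3)c(OC)cc2c1c(OC)cc(OC)c2OC
A3 | alternative 2 | pentacarbonyl{methoxy[4-methoxy-2-methyl-3-(triisopropylsilyloxymethyl)phenyl]methylidene}chromium | COC(c1ccc(OC)c(CO[Si](C(C)C)(C(C)C)C(C)C)c1C)=[Cr](=C=O)(=C=O)(=C=O)(=C=O)=C=O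
A4 | alternative 2 | 2-ethoxy-4,7-dimethoxy-5-methyl-6-(triisopropylsilyloxymethyl)naphthalen-1-ol | Cc1c(CO[Si](C(C)C)(C(C)C)C(C)C)c(OC)cc2c1c(OC)cc(OCC)c2O
A5 | alternative 3 | (Z)-3-(tert-butyldimethylsilyloxy)-1-{2,4-dimethoxy-6-[(4-methoxy-2-oxo-2H-pyran-6-yl)methyl]phenyl}-2-ethylidenebut-3-en-1-one | C/C=C(/C(=C)O[Si](C)(C)C(C)(C)C)C(=O)c1c(OC)cc(OC)cc1Cc1cc(OC)cc(=O)o1
A6 | alternative 3 | 7-(tert-butyldimethylsilyloxy)-6-{2,4-dimethoxy-6-[(4-methoxy-2-oxo-2H-pyran-6-yl)methyl]benzoyl}-2-methoxy-5-methyl-1,4-naphthoquinone | Cc1c(C(=O)c3c(OC)cc(OC)cc3Cc3cc(OC)cc(=O)o3)c(O[Si](C)(C)C(C)(C)C)cc2c1C(=O)C=C(OC)C2=O
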